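**Plan**
- Retrosynthesis: the acetic acid arm is cut first at C3–CH2, so C3 becomes the acetal carbon of a 1,2-dioxan-3-ylium ion. The ring is then cut at C5–C6 and O2–C3 into a C6–O1–O2 unit (a ketone-derived silylperoxycarbenium ion) and a C5–C4–C3 unit.
- Enabling feature: in the ring O1–O2–C3–C4–C5–C6, C3 carries the peroxy oxygen O2 and, with the arm off, is at aldehyde level, so C5 is the β-carbon of that aldehyde. C5–C4–C3 is therefore a homoenolate, i.e. the C1–C3 σ bond of a 2-methylcyclopropanol silyl ether; this polarity reversal lets C5 bond to electrophilic C6 while O2 closes on C3.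
- Forward: (R)-citronellal → methyl ketone 9 → silyl peroxyketal 13; cyclopropane acid 14 → siloxycyclopropane 18; one [3+3] annulation builds the whole 1,2-dioxane (step 12); the arm is joined last (step 14). No protecting group is used.
- Stereochemistry: the side-chain centre comes from (R)-citronellal; C4 from the untouched methyl-bearing carbon of 14; C6 is set in the annulation (E peroxycarbenium ion, chair-like array); C3 by axial attack on the half-chair dioxanylium ion.

Key step: step 12

Assumption: acid 14 is bought as the single (1S,2S) enantiomer; carbinol, ketal and acetal centres that are destroyed later are carried as epimer mixtures and left undefined in the SMILES.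

**Step 1**
Reactants: 1 (R)-citronellal [(3R)-3,7-dimethyloct-6-enal]
Product: 2 (4R)-4,8-dimethylnon-7-en-2-ol (C2 epimers)
Conditions: MeMgBr, Et2O, 0 °C; aq. NH4Cl
Reagents that add atoms: methylmagnesium bromide, C[Mg]Br
Why: Grignard 1,2-addition to the aldehyde; the new carbinol centre is uncontrolled and is removed by oxidation in step 5.

**Step 2**
Reactants: 2 (4R)-4,8-dimethylnon-7-en-2-ol
Product: 4 (4R)-4-methylheptane-1,6-diol, via ozonide 3 (not isolated)
Conditions: O3, CH2Cl2, −78 °C; then NaBH4, MeOH, −78 to 0 °C
Reagents that add atoms: ozone, [O-][O+]=O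
Why: Ozonolysis of the electron-rich trisubstituted alkene with hydride work-up cuts off the isopropylidene group and leaves the primary alcohol, with the remote stereocentre untouched.

**Step 3**
Reactants: 4 (4R)-4-methylheptane-1,6-diol
Product: 5 (4R)-6-hydroxy-4-methylheptyl 4-methylbenzenesulfonate
Conditions: TsCl (1.05 equiv), pyridine, CH2Cl2, 0 °C
Reagents that add atoms: 4-methylbenzenesulfonyl chloride, Cc1ccc(cc1)S(Cl)(=O)=O
Why: Selective O-sulfonylation of the primary over the secondary hydroxyl on steric grounds.

**Step 4**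
Reactants: 5 (4R)-6-hydroxy-4-methylheptyl 4-methylbenzenesulfonate; 6 (6-bromohexyl)benzene
Product: 8 (4R)-4-methyl-13-phenyltridecan-2-ol, via Grignard reagent 7 (not isolated)
Conditions: 6, Mg, THF; then 5, Li2CuCl4 (3 mol%), THF, −78 to 23 °C (2.3 equiv of 7)
Reagents that add atoms: none
Why: Copper-catalysed sp3–sp3 cross-coupling of a primary alkyl Grignard reagent with a primary tosylate, in which one equivalent of 7 serves as base for the free hydroxyl.

**Step 5**
Reactants: 8 (4R)-4-methyl-13-phenyltridecan-2-ol
Product: 9 (4R)-4-methyl-13-phenyltridecan-2-one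
Conditions: Dess–Martin periodinane, NaHCO3, CH2Cl2, 23 °C
Reagents that add atoms: none
Why: Dess–Martin oxidation of the secondary alcohol; the stereocentre is β to the carbonyl and cannot epimerise.

**Step 6**
Reactants: 9 (4R)-4-methyl-13-phenyltridecan-2-one
Product: 10 [(10R)-10,12-dimethyltridec-12-en-1-yl]benzene
Conditions: Ph3PCH3Br, KOtBu, THF, 0 to 23 °C
Reagents that add atoms: methyltriphenylphosphonium bromide, C[P+](c1ccccc1)(c1ccccc1)c1ccccc1.[Br-]
Why: Wittig methylenation of the methyl ketone gives the 1,1-disubstituted alkene that can deliver the ketone O-oxide.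

**Step 7**
Reactants: 10 [(10R)-10,12-dimethyltridec-12-en-1-yl]benzene
Product: 12 [(10R)-12-hydroperoxy-12-methoxy-10-methyltridecyl]benzene (C12 epimers), via carbonyl oxide 11 (not isolated)
Conditions: O3 (1 equiv), CH2Cl2/MeOH 4:1, −78 °C
Reagents that add atoms: ozone, [O-][O+]=O; methanol, CO
Why: Criegee ozonolysis, in which the primary ozonide should fragment to formaldehyde and the more substituted (ketone) carbonyl oxide, which methanol traps as the α-methoxy hydroperoxide while the far less reactive arene is spared.

**Step 8**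
Reactants: 12 [(10R)-12-hydroperoxy-12-methoxy-10-methyltridecyl]benzene
Product: 13 triethyl{[(4R)-2-methoxy-4-methyl-13-phenyltridecan-2-yl]peroxy}silane (C2 epimers)
Conditions: Et3SiCl, imidazole, DMF, 0 °C
Reagents that add atoms: chlorotriethylsilane, CC[Si](Cl)(CC)CC
Why: O-silylation of the hydroperoxide gives the silyl peroxyketal, the established precursor of a peroxycarbenium ion.

**Step 9**
Reactants: 14 (1S,2S)-2-methylcyclopropane-1-carboxylic acid
Product: 15 1-[(1S,2S)-2-methylcyclopropyl]ethan-1-one
Conditions: MeLi (2.2 equiv), Et2O, 0 °C; aq. NH4Cl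
Reagents that add atoms: methyllithium, [Li]C
Why: Methyllithium adds to the lithium carboxylate to give a dilithio gem-diolate that collapses to the methyl ketone only on work-up, with both ring centres retained.

**Step 10**
Reactants: 15 1-[(1S,2S)-2-methylcyclopropyl]ethan-1-one
Product: 16 (1S,2S)-2-methylcyclopropyl acetate
Conditions: (CF3CO)2O, urea·H2O2, Na2HPO4, CH2Cl2, 0 to 23 °C
Reagents that add atoms: trifluoroperoxyacetic acid (formed in the flask), OOC(=O)C(F)(F)F
Why: Baeyer–Villiger oxidation, in which the cyclopropyl group migrates in preference to methyl and with retention at the migrating carbon.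

**Step 11**
Reactants: 16 (1S,2S)-2-methylcyclopropyl acetate
Product: 18 triethyl{[(1S,2S)-2-methylcyclopropyl]oxy}silane, via lithium alkoxide 17 (not isolated)
Conditions: MeLi (2.1 equiv), Et2O, −78 to 0 °C; then Et3SiCl, −78 to 23 °C
Reagents that add atoms: chlorotriethylsilane, CC[Si](Cl)(CC)CC
Why: Acyl cleavage by methyllithium gives the lithium cyclopropanolate, which is silylated in the same flask so that the volatile, easily ring-opened free cyclopropanol is never handled.

**Step 12**
Reactants: 13 triethyl{[(4R)-2-methoxy-4-methyl-13-phenyltridecan-2-yl]peroxy}silane; 18 triethyl{[(1S,2S)-2-methylcyclopropyl]oxy}silane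
Product: 21 triethyl({(4S,6R)-4,6-dimethyl-6-[(2R)-2-methyl-11-phenylundecyl]-1,2-dioxan-3-yl}oxy)silane (C3 epimers), via peroxycarbenium ion 19 (not isolated), via oxocarbenium ion 20 (not isolated)
Conditions: 18 (1.5 equiv), Et3SiOSO2CF3 (0.2 equiv), 2,6-di-tert-butyl-4-methylpyridine (0.3 equiv), CH2Cl2, −78 to −40 °C; NaHCO3 quench
Reagents that add atoms: none
Why: Proposed new method: Et3SiOSO2CF3 abstracts methoxide from 13 to give the ketone-derived peroxycarbenium ion 19 (the C6–O1–O2 unit); the oxygen-activated C1–C3 σ bond of 18 attacks it through its unsubstituted CH2 (the future C5), which forms C5–C6 and opens the three-membered ring to the silyloxocarbenium ion 20, whose C3 is then captured by the silylated peroxy oxygen O2 in a 6-exo-trig closure with release of the silyl cation that carries the chain, overall a formal [3+3] annulation of a peroxycarbenium ion with an aldehyde homoenolate. The closest known reaction types are the Lewis-acid [3+2] annulation of silylperoxycarbenium ions with alkenes to 1,2-dioxolanes, Mukaiyama- and Sakurai-type additions to the same ions, and the electrophilic ring opening of siloxycyclopropanes as homoenolate equivalents. C4 is the methyl-bearing cyclopropane carbon, is not involved in any bond change and keeps its configuration; C3 forms as an acetal epimer mixture that is erased in step 14. The new quaternary centre C6 is set by the face of 19 that is attacked: the peroxy group should lie anti to the branched chain (E ion), and if C–C and C–O bond formation pass through a compact chair-like array with the C4 methyl equatorial, the chain ends equatorial and the C6 methyl axial, which is the 4,6-relationship of the target; this bias is expected to be modest and the C6 epimer would be removed by chromatography at this stage. The step needs regioselective cleavage of the C1–C3 bond (secured by the siloxy donor at C1 and by attack at the least substituted carbon) and interception of 19 before Criegee/Hock-type fragmentation (secured by low temperature, excess 18 and a hindered base that suppresses protodesilylation of 18).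

**Step 13**
Reactants: 22 trimethylsilyl acetate
Product: 24 1,1-bis(trimethylsilyloxy)ethene, via lithium enolate 23 (not isolated)
Conditions: LiN(iPr)2, THF, −78 °C; then Me3SiCl, −78 to 23 °C; distillation
Reagents that add atoms: chlorotrimethylsilane, C[Si](C)(C)Cl
Why: Deprotonation of the silyl ester and O-silylation of the enolate give the ketene bis(silyl) acetal, an acetic acid enolate equivalent that releases the free acid on work-up.

**Step 14**
Reactants: 21 triethyl({(4S,6R)-4,6-dimethyl-6-[(2R)-2-methyl-11-phenylundecyl]-1,2-dioxan-3-yl}oxy)silane; 24 1,1-bis(trimethylsilyloxy)ethene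
Product: 27 2-{(3S,4S,6R)-4,6-dimethyl-6-[(2R)-2-methyl-11-phenylundecyl]-1,2-dioxan-3-yl}acetic acid (CNP0181677.1), via dioxanylium ion 25 (not isolated), via silyl ester 26 (not isolated)
Conditions: 24 (2 equiv), Me3SiOSO2CF3 (0.3 equiv), CH2Cl2, −78 °C; aq. citric acid work-up
Reagents that add atoms: none
Why: Me3SiOSO2CF3 ionises the silyl peroxy-acetal to the 1,2-dioxan-3-ylium ion 25, which the ketene acetal captures (Mukaiyama-type substitution of cyclic peroxy acetals, as known for 3-alkoxy-1,2-dioxolanes and for C10 of artemisinin-type trioxanes) by axial attack on the half-chair that holds the C4 methyl and the C6 chain pseudo-equatorial, which should set C3 cis to the C4 methyl (3S), and the work-up cleaves silyl ester 26.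

**Compound list**
1 | (R)-citronellal, (3R)-3,7-dimethyloct-6-enal | C[C@H](CCC=C(C)C)CC=O | starting material
2 | (4R)-4,8-dimethylnon-7-en-2-ol (C2 epimers) | C[C@H](CCC=C(C)C)CC(C)O | intermediate
3 | 5-[(3R)-5-hydroxy-3-methylhexyl]-3,3-dimethyl-1,2,4-trioxolane (ozonide) | C[C@H](CCC1OOC(C)(C)O1)CC(C)O | intermediate (not isolated)
4 | (4R)-4-methylheptane-1,6-diol | C[C@H](CCCO)CC(C)O | intermediate
5 | (4R)-6-hydroxy-4-methylheptyl 4-methylbenzenesulfonate | C[C@H](CCCOS(=O)(=O)c1ccc(C)cc1)CC(C)O | intermediate
6 | (6-bromohexyl)benzene | BrCCCCCCc1ccccc1 | starting material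
7 | (6-phenylhexyl)magnesium bromide | Br[Mg]CCCCCCc1ccccc1 | intermediate (not isolated)
8 | (4R)-4-methyl-13-phenyltridecan-2-ol (C2 epimers) | C[C@H](CCCCCCCCCc1ccccc1)CC(C)O | intermediate
9 | (4R)-4-methyl-13-phenyltridecan-2-one | C[C@H](CCCCCCCCCc1ccccc1)CC(C)=O | intermediate
10 | [(10R)-10,12-dimethyltridec-12-en-1-yl]benzene | C[C@H](CCCCCCCCCc1ccccc1)CC(C)=C | intermediate
11 | (4R)-4-methyl-13-phenyltridecan-2-one O-oxide (carbonyl oxide) | C[C@H](CCCCCCCCCc1ccccc1)CC(C)=[O+][O-] | intermediate (not isolated)
12 | [(10R)-12-hydroperoxy-12-methoxy-10-methyltridecyl]benzene (C12 epimers) | C[C@H](CCCCCCCCCc1ccccc1)CC(C)(OC)OO | intermediate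
13 | triethyl{[(4R)-2-methoxy-4-methyl-13-phenyltridecan-2-yl]peroxy}silane (C2 epimers) | C[C@H](CCCCCCCCCc1ccccc1)CC(C)(OC)OO[Si](CC)(CC)CC | intermediate
14 | (1S,2S)-2-methylcyclopropane-1-carboxylic acid | C[C@H]1C[C@@H]1C(=O)O | starting material
15 | 1-[(1S,2S)-2-methylcyclopropyl]ethan-1-one | C[C@H]1C[C@@H]1C(C)=O | intermediate
16 | (1S,2S)-2-methylcyclopropyl acetate | C[C@H]1C[C@@H]1OC(C)=O | intermediate
17 | lithium (1S,2S)-2-methylcyclopropan-1-olate | C[C@H]1C[C@@H]1[O-].[Li+] | intermediate (not isolated)
18 | triethyl{[(1S,2S)-2-methylcyclopropyl]oxy}silane | C[C@H]1C[C@@H]1O[Si](CC)(CC)CC | intermediate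
19 | [(4R)-4-methyl-13-phenyltridecan-2-ylidene](triethylsilylperoxy)oxonium trifluoromethanesulfonate (peroxycarbenium ion) | C[C@H](CCCCCCCCCc1ccccc1)CC(C)=[O+]O[Si](CC)(CC)CC.[O-]S(=O)(=O)C(F)(F)F | intermediate (not isolated)
20 | [(2S,4R,6R)-2,4,6-trimethyl-15-phenyl-4-(triethylsilylperoxy)pentadecylidene](triethylsilyl)oxonium trifluoromethanesulfonate | C[C@H](CCCCCCCCCc1ccccc1)C[C@](OO[Si](CC)(CC)CC)(C)C[C@H](C)C=[O+][Si](CC)(CC)CC.[O-]S(=O)(=O)C(F)(F)F | intermediate (not isolated)
21 | triethyl({(4S,6R)-4,6-dimethyl-6-[(2R)-2-methyl-11-phenylundecyl]-1,2-dioxan-3-yl}oxy)silane (C3 epimers) | C[C@H](CCCCCCCCCc1ccccc1)C[C@]1(C)C[C@H](C)C(O[Si](CC)(CC)CC)OO1 | intermediate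
22 | trimethylsilyl acetate | CC(=O)O[Si](C)(C)C | starting material
23 | lithium 1-(trimethylsilyloxy)ethen-1-olate | C=C([O-])O[Si](C)(C)C.[Li+] | intermediate (not isolated)
24 | 1,1-bis(trimethylsilyloxy)ethene | C=C(O[Si](C)(C)C)O[Si](C)(C)C | intermediate
25 | (4S,6R)-4,6-dimethyl-6-[(2R)-2-methyl-11-phenylundecyl]-1,2-dioxan-3-ylium trifluoromethanesulfonate | C[C@H](CCCCCCCCCc1ccccc1)C[C@]1(C)C[C@H](C)C=[O+]O1.[O-]S(=O)(=O)C(F)(F)F | intermediate (not isolated)
26 | trimethylsilyl 2-{(3S,4S,6R)-4,6-dimethyl-6-[(2R)-2-methyl-11-phenylundecyl]-1,2-dioxan-3-yl}acetate | C[C@H](CCCCCCCCCc1ccccc1)C[C@]1(C)C[C@H](C)[C@H](CC(=O)O[Si](C)(C)C)OO1 | intermediate (not isolated)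
27 | 2-{(3S,4S,6R)-4,6-dimethyl-6-[(2R)-2-methyl-11-phenylundecyl]-1,2-dioxan-3-yl}acetic acid | C[C@H](CCCCCCCCCc1ccccc1)C[C@]1(C)C[C@H](C)[C@H](CC(=O)O)OO1 | target

**Step count**
Total: 14 steps. Longest linear sequence: 10 steps (steps 1–8, 12, 14).

**Steps most likely to fail**

1. Step 12 (proposed new method). The cyclopropane σ bond may be too weak a nucleophile, so that ion 19 decays by Criegee/Hock-type fragmentation or 18 is consumed by protodesilylative ring opening; face selection at C6 may also be low. The fallback uses known chemistry, sets out from ketone 9 and comes back at 21. Kinetic enolisation of 9 at the methyl group (LiN(iPr)2, THF, −78 °C) and trapping with PhNTf2 would give the enol triflate F1. Negishi coupling (Pd(PPh3)4, THF/DMA) with the zinc reagent F2, made from commercial methyl (R)-3-bromo-2-methylpropanoate and zinc dust, would give the 1,1-disubstituted alkene ester F3, which already carries the C4 centre. Mukaiyama–Isayama hydroperoxysilylation (Co(acac)2, O2, Et3SiH) would give the tertiary silyl peroxide F4; C6 is not controlled in this step, so the epimers would be separated later. Reduction with iBu2AlH at −78 °C would give the aldehyde F5, and HF·pyridine would free the hydroperoxide, which closes to the lactol F6. Silylation (Et3SiCl, imidazole) would return to 21.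

2. Step 14. Attack anti to the neighbouring C4 methyl (loss of facial selectivity at C3) or fragmentation of ion 25 may compete. The fallback sets out from 21 and comes back at 27, and replaces the substitution by an olefination and a kinetic 6-exo peroxy-Michael closure. HF·pyridine would convert 21 into the lactol F6; methyl (triphenylphosphoranylidene)acetate would open it to the hydroperoxy enoate F7. Et2NH in CF3CH2OH at 0 °C would close F7 to the methyl ester F8, with the 3-epimer separated, and LiOH in THF/H2O at 0 °C would give 27.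

3. Step 7. The primary ozonide may cleave towards formaldehyde O-oxide and return ketone 9, or the hydroperoxy ketal may lose methanol and hydrogen peroxide on work-up. The fallback sets out from ketone 9 and comes back at 12 without ozone. HC(OMe)3 and MeOH with catalytic TsOH would give the dimethyl ketal F9, and acid-catalysed perhydrolysis with anhydrous H2O2 in Et2O would exchange one methoxy group for the hydroperoxy group to give 12.

**Further compounds**
F1 | step 12 | (4R)-4-methyl-13-phenyltridec-1-en-2-yl trifluoromethanesulfonate | C[C@H](CCCCCCCCCc1ccccc1)CC(=C)OS(=O)(=O)C(F)(F)F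
F2 | step 12 | [(2R)-3-methoxy-2-methyl-3-oxopropyl]zinc bromide | Br[Zn]C[C@H](C)C(=O)OC
F3 | step 12 | methyl (2S)-2-methyl-4-[(2R)-2-methyl-11-phenylundecyl]pent-4-enoate | C[C@H](CCCCCCCCCc1ccccc1)CC(=C)C[C@H](C)C(=O)OC
F4 | step 12 | methyl (2S,4R,6R)-2,4,6-trimethyl-15-phenyl-4-(triethylsilylperoxy)pentadecanoate (formed with its C4 epimer) | C[C@H](CCCCCCCCCc1ccccc1)C[C@](OO[Si](CC)(CC)CC)(C)C[C@H](C)C(=O)OC
F5 | step 12 | (2S,4R,6R)-2,4,6-trimethyl-15-phenyl-4-(triethylsilylperoxy)pentadecanal | C[C@H](CCCCCCCCCc1ccccc1)C[C@](OO[Si](CC)(CC)CC)(C)C[C@H](C)C=O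
F6 | step 12 | (4S,6R)-4,6-dimethyl-6-[(2R)-2-methyl-11-phenylundecyl]-1,2-dioxan-3-ol (C3 epimers) | C[C@H](CCCCCCCCCc1ccccc1)C[C@]1(C)C[C@H](C)C(O)OO1
F7 | step 14 | methyl (2E,4S,6R,8R)-6-hydroperoxy-4,6,8-trimethyl-17-phenylheptadec-2-enoate | C[C@H](CCCCCCCCCc1ccccc1)C[C@](OO)(C)C[C@H](C)/C=C/C(=O)OC
F8 | step 14 | methyl 2-{(3S,4S,6R)-4,6-dimethyl-6-[(2R)-2-methyl-11-phenylundecyl]-1,2-dioxan-3-yl}acetate | C[C@H](CCCCCCCCCc1ccccc1)C[C@]1(C)C[C@H](C)[C@H](CC(=O)OC)OO1
F9 | step 7 | [(10R)-12,12-dimethoxy-10-methyltridecyl]benzene | C[C@H](CCCCCCCCCc1ccccc1)CC(C)(OC)OC
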